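**Retrosynthetic overview**

1. Chain numbering: ring A–C1(Me)–C2(OH)–C3(Me)–C4(OH)–C5(Me)=C6–C7(Me)–ring B–C8(Me)–C9(OH)–C10–C11. No ring is built: rings A and B both come from the same bought, symmetric 2,6-diethyl-3,5-dimethyl-4-pyranone, dearomatised once to its 2-ethylidene-2H-pyran silyl dienol ether; one batch serves both halves.
2. C6–C7 (last C–C bond): nickel-catalysed enantioconvergent reductive coupling of a ring A vinyl bromide with a ring B lateral chloride; sets C7.
3. C1–C2: vinylogous Mukaiyama aldol of the dienol ether with the C2 aldehyde (Felkin, 1,2-anti); sets C1 and C2.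
4. C8–C9: catalytic enantioselective anti vinylogous aldol of the same dienol ether with propanal, then chlorination of the second ethyl group through a second dearomatisation.
5. Linker C2–C6: methacrolein → (E)-3-bromo-2-methylacrolein, catalytic anti-crotylboration (C3, C4), ozonolysis. Ring A is attached to the linker first, the ring B half is made separately, and the two halves are joined last.

Assumption: 2,6-diethyl-3,5-dimethyl-4H-pyran-4-one is bought as a catalogue heteroaromatic (it is the one-pot polyphosphoric acid condensation product of pentan-3-one and propanoic acid).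
Assumption: in the catalyst-controlled steps 2, 7 and 9 the catalyst antipode named is the one expected from the parent reactions (recalled, not checked); if a first run shows the opposite sense, the mirror-image catalyst is used and nothing else changes.

Compounds are numbered in the order in which they enter the forward route.

**Route**

Step 1
Reactants: 1 methacrolein
Product: 3 (2E)-3-bromo-2-methylprop-2-enal, via 2,3-dibromo-2-methylpropanal 2 (not isolated)
Conditions: Br2, CH2Cl2, −78 → 0 °C; then Et3N, 0 °C → rt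
Reagents that add atoms: bromine, BrBr
Why: Bromination–dehydrobromination: Br2 adds across the enal C=C and Et3N then removes the C3–H with loss of the tertiary α-bromide, giving the conjugated bromo enal as the more stable (E) isomer (Br trans to CHO).

Step 2
Reactants: 3 (2E)-3-bromo-2-methylprop-2-enal; 4 (E)-crotylboronic acid pinacol ester
Product: 6 (1E,3R,4R)-1-bromo-2,4-dimethylhexa-1,5-dien-3-ol, via pinacol borate ester 5 (not isolated)
Conditions: (R)-TRIP phosphoric acid [(R)-3,3'-bis(2,4,6-triisopropylphenyl)-1,1'-binaphthyl-2,2'-diyl hydrogen phosphate] (5 mol %), 4 Å MS, toluene, −30 °C; aq. NaHCO3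
Reagents that add atoms: none
Why: Chiral-phosphoric-acid-catalysed crotylboration through a chair six-membered transition state: the (E)-crotyl geometry gives the anti relationship and the (R)-acid directs attack to the Re face of the enal, which sets chain C4 (R) and C3 (R).

Step 3
Reactants: 6 (1E,3R,4R)-1-bromo-2,4-dimethylhexa-1,5-dien-3-ol
Product: 7 {[(1E,3R,4R)-1-bromo-2,4-dimethylhexa-1,5-dien-3-yl]oxy}(tert-butyl)dimethylsilane
Conditions: TBSOTf, 2,6-lutidine, CH2Cl2, −78 → 0 °C
Reagents that add atoms: tert-butyldimethylsilyl trifluoromethanesulfonate (TBSOTf), CC(C)(C)[Si](C)(C)OS(=O)(=O)C(F)(F)F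
Why: Silyl triflate silylation of a hindered secondary allylic alcohol; no stereocentre is touched.

Step 4
Reactants: 7 {[(1E,3R,4R)-1-bromo-2,4-dimethylhexa-1,5-dien-3-yl]oxy}(tert-butyl)dimethylsilane
Product: 9 (2S,3R,4E)-5-bromo-3-{[tert-butyl(dimethyl)silyl]oxy}-2,4-dimethylpent-4-enal, via ozonide 8 (not isolated)
Conditions: O3, CH2Cl2, −78 °C (Sudan Red 7B end-point); then PPh3, −78 °C → rt
Reagents that add atoms: ozone, [O-][O+]=O
Why: Ozonolysis: the terminal monosubstituted alkene reacts faster than the electron-poor, hindered bromoalkene, and PPh3 reduces the ozonide under neutral conditions so the α-stereocentre (chain C3) is not epimerised.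

Step 5
Reactants: 10 2,6-diethyl-3,5-dimethyl-4H-pyran-4-one
Product: 11 tert-butyl{[(2Z)-6-ethyl-2-ethylidene-3,5-dimethyl-2H-pyran-4-yl]oxy}dimethylsilane
Conditions: TBSOTf (1.05 equiv), Et3N (1.2 equiv), CH2Cl2, −78 → 0 °C; concentrate, triturate with dry pentane, filter under argon, evaporate; kept as a CH2Cl2 stock solution under argon for steps 6 and 7
Reagents that add atoms: tert-butyldimethylsilyl trifluoromethanesulfonate (TBSOTf), CC(C)(C)[Si](C)(C)OS(=O)(=O)C(F)(F)F
Why: Proposed new method: soft enolisation of a 2-alkyl-4-pyranone to its dearomatised silyl dienol ether (closest known: anhydrobase formation by lateral deprotonation of 2-alkylpyrylium salts, and silyl triflate/amine soft enolisation of ketones and vinylogous esters) — TBSOTf O-silylates the pyranone carbonyl to a 4-silyloxypyrylium ion whose ethyl CH2 is acidic enough for Et3N, and because the resulting 2-ethylidene-2H-pyran is neutral the second, equivalent ethyl group does not react, so the symmetry is broken in the same event; the exocyclic methyl turns away from the ring methyl, giving the (Z) alkene.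

Step 6
Reactants: 11 tert-butyl{[(2Z)-6-ethyl-2-ethylidene-3,5-dimethyl-2H-pyran-4-yl]oxy}dimethylsilane; 9 (2S,3R,4E)-5-bromo-3-{[tert-butyl(dimethyl)silyl]oxy}-2,4-dimethylpent-4-enal
Product: 12 2-[(2R,3R,4R,5R,6E)-7-bromo-3,5-bis{[tert-butyl(dimethyl)silyl]oxy}-4,6-dimethylhept-6-en-2-yl]-6-ethyl-3,5-dimethyl-4H-pyran-4-one
Conditions: 11 (1.5 equiv), 9 (1.0 equiv), TBSOTf (20 mol %), 2,6-di-tert-butyl-4-methylpyridine (10 mol %), CH2Cl2, −78 → −40 °C; aq. NaHCO3
Reagents that add atoms: none
Why: Proposed new method: silyl-triflate-catalysed vinylogous Mukaiyama aldol of a 2-alkylidene-2H-pyran (closest known: silyl-triflate-catalysed Mukaiyama aldols of silyl enol ethers, and lateral aldol additions of lithiated 2-alkyl-4-pyranones) — TBSOTf silylates the aldehyde oxygen of 9, the exocyclic carbon of 11 attacks through an open antiperiplanar transition state, and rearomatisation gives the 4-silyloxypyrylium triflate of the product, which hands its silyl group to the next aldehyde, so the net result is transfer of the silyl group of 11 to the new oxygen; Felkin–Anh control by the C3 methyl, reinforced by 1,3-anti induction from the C4 silyloxy group, sets C2 (R), and the open transition state that turns the aldehyde chain away from the ring methyl sets C1 (R, 1,2-anti).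

Step 7
Reactants: 11 tert-butyl{[(2Z)-6-ethyl-2-ethylidene-3,5-dimethyl-2H-pyran-4-yl]oxy}dimethylsilane; 13 propanal
Product: 15 2-ethyl-6-[(2S,3S)-3-hydroxypentan-2-yl]-3,5-dimethyl-4H-pyran-4-one, via trichlorosilyl ether 14 (not isolated)
Conditions: 11 (1.2 equiv), 13 (1.0 equiv), SiCl4 (1.1 equiv), (R,R)-dimeric phosphoramide [two (R)-N,N'-dimethyl-1,1'-binaphthyl-2,2'-diamine phosphoramide units joined by an N,N'-dimethylpentane-1,5-diamine tether] (5 mol %), iPr2NEt (10 mol %), CH2Cl2, −78 °C; sat. aq. NaHCO3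
Reagents that add atoms: none
Why: Proposed new method: Lewis-base-activated SiCl4 vinylogous Mukaiyama aldol (closest known: phosphoramide/SiCl4-catalysed additions of γ-substituted silyl dienol ethers and silyl ketene acetals to aldehydes, anti-selective whatever the enol ether geometry) — the phosphoramide-bound trichlorosilyl cation activates propanal, dienol ether 11 attacks its Re face through an open transition state to set C9 (S) and, by the anti preference, C8 (S), and rearomatisation to the pyranone drives the step; the bidentate phosphoramide should bind silicon far better than the pyranone carbonyl, keeping the achiral background path slow.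

Step 8
Reactants: 15 2-ethyl-6-[(2S,3S)-3-hydroxypentan-2-yl]-3,5-dimethyl-4H-pyran-4-one
Product: 18 2-[(2S,3S)-3-{[tert-butyl(dimethyl)silyl]oxy}pentan-2-yl]-6-(1-chloroethyl)-3,5-dimethyl-4H-pyran-4-one (1:1 epimers at the chlorine-bearing carbon), via silyl ether 16 (not isolated), via silyl dienol ether 17 (not isolated)
Conditions: TBSOTf (2.2 equiv), Et3N (2.3 equiv), CH2Cl2, −78 → −20 °C; then NCS (1.05 equiv), −78 °C; aq. NaHCO3
Reagents that add atoms: tert-butyldimethylsilyl trifluoromethanesulfonate (TBSOTf), CC(C)(C)[Si](C)(C)OS(=O)(=O)C(F)(F)F; N-chlorosuccinimide (NCS), ClN1C(=O)CCC1=O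
Why: Proposed new method: the soft enolisation of step 5 followed by electrophilic chlorination of the silyl dienol ether (closest known: α-chlorination of silyl enol ethers with NCS) — one equivalent of TBSOTf protects the C9 hydroxyl, the second gives the pyrylium ion that Et3N deprotonates at the unhindered ethyl CH2 (the C8 methine would give a strained tetrasubstituted exocyclic alkene, so C8 is not scrambled), and NCS chlorinates the exocyclic carbon with rearomatisation; the new C–Cl centre forms as both epimers, which does not matter because step 9 is stereoconvergent.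

Step 9
Reactants: 12 2-[(2R,3R,4R,5R,6E)-7-bromo-3,5-bis{[tert-butyl(dimethyl)silyl]oxy}-4,6-dimethylhept-6-en-2-yl]-6-ethyl-3,5-dimethyl-4H-pyran-4-one; 18 2-[(2S,3S)-3-{[tert-butyl(dimethyl)silyl]oxy}pentan-2-yl]-6-(1-chloroethyl)-3,5-dimethyl-4H-pyran-4-one
Product: 19 2-[(2R,3R,4R,5R,6E,8R)-3,5-bis{[tert-butyl(dimethyl)silyl]oxy}-8-{6-[(2S,3S)-3-{[tert-butyl(dimethyl)silyl]oxy}pentan-2-yl]-3,5-dimethyl-4-oxo-4H-pyran-2-yl}-4,6-dimethylnon-6-en-2-yl]-6-ethyl-3,5-dimethyl-4H-pyran-4-one
Conditions: 12 (1.0 equiv), 18 (1.2 equiv), NiCl2(dme) (10 mol %), (3aS,3a'S,8aR,8a'R)-2,2'-(cyclopropane-1,1-diyl)bis(3a,8a-dihydro-8H-indeno[1,2-d]oxazole) (11 mol %), Mn powder (3 equiv), NaI (0.5 equiv), DMA, 0 °C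
Reagents that add atoms: none
Why: Proposed new method: nickel-catalysed enantioconvergent reductive cross-coupling of a vinyl bromide with a racemic secondary lateral chloride (closest known: the same NiCl2(dme)/bis(oxazoline)/Mn coupling of vinyl bromides with 1-chloroethylarenes) — halogen abstraction gives a planar pyranone-stabilised radical so both epimers of 18 converge, the alkenylnickel–bis(oxazoline) complex captures it and reductive elimination sets C7 (R) under ligand control with retention of the (E)-alkene; no base is present, so the acidic C7–H next to ring B and the alkene is not epimerised.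

Step 10
Reactants: 19 tris-silyl ether (name as in step 9)
Product: 20 2-[(2R,3R,4R,5R,6E,8R)-3,5-dihydroxy-8-{6-[(2S,3S)-3-hydroxypentan-2-yl]-3,5-dimethyl-4-oxo-4H-pyran-2-yl}-4,6-dimethylnon-6-en-2-yl]-6-ethyl-3,5-dimethyl-4H-pyran-4-one (CNP0408419.9)
Conditions: HF·pyridine, pyridine, THF, 0 °C → rt
Reagents that add atoms: none
Why: Buffered fluoride desilylation removes all three TBS ethers; the non-basic medium avoids retro-aldol cleavage, dehydration of the β-hydroxy pyranone arms and epimerisation at C7.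

**Compound list**

1 | methacrolein (2-methylprop-2-enal) | CC(=C)C=O | starting material
2 | 2,3-dibromo-2-methylpropanal (racemic) | CC(Br)(CBr)C=O | intermediate
3 | (2E)-3-bromo-2-methylprop-2-enal | O=C/C(C)=C/Br | intermediate
4 | (E)-crotylboronic acid pinacol ester, 2-[(2E)-but-2-en-1-yl]-4,4,5,5-tetramethyl-1,3,2-dioxaborolane | C/C=C/CB1OC(C)(C)C(C)(C)O1 | starting material
5 | 2-{[(1E,3R,4R)-1-bromo-2,4-dimethylhexa-1,5-dien-3-yl]oxy}-4,4,5,5-tetramethyl-1,3,2-dioxaborolane | C=C[C@@H](C)[C@@H](OB1OC(C)(C)C(C)(C)O1)/C(C)=C/Br | intermediate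
6 | (1E,3R,4R)-1-bromo-2,4-dimethylhexa-1,5-dien-3-ol | C=C[C@@H](C)[C@@H](O)/C(C)=C/Br | intermediate
7 | {[(1E,3R,4R)-1-bromo-2,4-dimethylhexa-1,5-dien-3-yl]oxy}(tert-butyl)dimethylsilane | C=C[C@@H](C)[C@@H](O[Si](C)(C)C(C)(C)C)/C(C)=C/Br | intermediate
8 | 3-[(2S,3R,4E)-5-bromo-3-{[tert-butyl(dimethyl)silyl]oxy}-4-methylpent-4-en-2-yl]-1,2,4-trioxolane (both epimers at the ring carbon) | O1COOC1[C@@H](C)[C@@H](O[Si](C)(C)C(C)(C)C)/C(C)=C/Br | intermediate
9 | (2S,3R,4E)-5-bromo-3-{[tert-butyl(dimethyl)silyl]oxy}-2,4-dimethylpent-4-enal | O=C[C@@H](C)[C@@H](O[Si](C)(C)C(C)(C)C)/C(C)=C/Br | intermediate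
10 | 2,6-diethyl-3,5-dimethyl-4H-pyran-4-one | CCc1oc(CC)c(C)c(=O)c1C | starting material
11 | tert-butyl{[(2Z)-6-ethyl-2-ethylidene-3,5-dimethyl-2H-pyran-4-yl]oxy}dimethylsilane | C/C=C1\OC(CC)=C(C)C(O[Si](C)(C)C(C)(C)C)=C1C | intermediate
12 | 2-[(2R,3R,4R,5R,6E)-7-bromo-3,5-bis{[tert-butyl(dimethyl)silyl]oxy}-4,6-dimethylhept-6-en-2-yl]-6-ethyl-3,5-dimethyl-4H-pyran-4-one | CCc1oc([C@H](C)[C@H](O[Si](C)(C)C(C)(C)C)[C@@H](C)[C@@H](O[Si](C)(C)C(C)(C)C)/C(C)=C/Br)c(C)c(=O)c1C | intermediate
13 | propanal | CCC=O | starting material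
14 | trichloro{[(2S,3S)-2-(6-ethyl-3,5-dimethyl-4-oxo-4H-pyran-2-yl)pentan-3-yl]oxy}silane | CCc1oc([C@@H](C)[C@@H](O[Si](Cl)(Cl)Cl)CC)c(C)c(=O)c1C | intermediate
15 | 2-ethyl-6-[(2S,3S)-3-hydroxypentan-2-yl]-3,5-dimethyl-4H-pyran-4-one | CCc1oc([C@@H](C)[C@@H](O)CC)c(C)c(=O)c1C | intermediate
16 | 2-[(2S,3S)-3-{[tert-butyl(dimethyl)silyl]oxy}pentan-2-yl]-6-ethyl-3,5-dimethyl-4H-pyran-4-one | CCc1oc([C@@H](C)[C@@H](O[Si](C)(C)C(C)(C)C)CC)c(C)c(=O)c1C | intermediate
17 | tert-butyl({(2S,3S)-2-[(6Z)-4-{[tert-butyl(dimethyl)silyl]oxy}-6-ethylidene-3,5-dimethyl-6H-pyran-2-yl]pentan-3-yl}oxy)dimethylsilane | C/C=C1\OC([C@@H](C)[C@@H](O[Si](C)(C)C(C)(C)C)CC)=C(C)C(O[Si](C)(C)C(C)(C)C)=C1C | intermediate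
18 | 2-[(2S,3S)-3-{[tert-butyl(dimethyl)silyl]oxy}pentan-2-yl]-6-(1-chloroethyl)-3,5-dimethyl-4H-pyran-4-one (1:1 epimers at the chlorine-bearing carbon) | CC(Cl)c1oc([C@@H](C)[C@@H](O[Si](C)(C)C(C)(C)C)CC)c(C)c(=O)c1C | intermediate
19 | 2-[(2R,3R,4R,5R,6E,8R)-3,5-bis{[tert-butyl(dimethyl)silyl]oxy}-8-{6-[(2S,3S)-3-{[tert-butyl(dimethyl)silyl]oxy}pentan-2-yl]-3,5-dimethyl-4-oxo-4H-pyran-2-yl}-4,6-dimethylnon-6-en-2-yl]-6-ethyl-3,5-dimethyl-4H-pyran-4-one | CCc1oc([C@H](C)[C@H](O[Si](C)(C)C(C)(C)C)[C@@H](C)[C@@H](O[Si](C)(C)C(C)(C)C)/C(C)=C/[C@@H](C)c2oc([C@@H](C)[C@@H](O[Si](C)(C)C(C)(C)C)CC)c(C)c(=O)c2C)c(C)c(=O)c1C | intermediate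
20 | 2-[(2R,3R,4R,5R,6E,8R)-3,5-dihydroxy-8-{6-[(2S,3S)-3-hydroxypentan-2-yl]-3,5-dimethyl-4-oxo-4H-pyran-2-yl}-4,6-dimethylnon-6-en-2-yl]-6-ethyl-3,5-dimethyl-4H-pyran-4-one | CCc1oc([C@H](C)[C@H](O)[C@@H](C)[C@@H](O)/C(C)=C/[C@@H](C)c2oc([C@@H](C)[C@@H](O)CC)c(C)c(=O)c2C)c(C)c(=O)c1C | target

**Step count and risks**

Total step count: 10. Longest linear sequence: 7 steps (steps 1, 2, 3, 4, 6, 9, 10). Step 5 supplies dienol ether 11 to both halves; the ring B branch is steps 5, 7 and 8.

The three steps most likely to fail: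

Step 7 (catalytic asymmetric vinylogous aldol). The enantio- and anti-selectivity are unproven for this nucleophile, aliphatic aldehydes are the slower substrates of this catalyst system, and the Lewis-basic pyranone may open an achiral background path. The fallback sets out from 11 and 13 and returns at 15. Compound 11 and propanal are combined with BF3·OEt2 in CH2Cl2 at −78 °C, an achiral vinylogous Mukaiyama aldol that gives racemic anti-2-ethyl-6-(3-hydroxypentan-2-yl)-3,5-dimethyl-4H-pyran-4-one F1. Lipase kinetic resolution (Burkholderia cepacia lipase, vinyl acetate, tert-butyl methyl ether, 30 °C) then acetylates the (3R)-carbinol enantiomer, as the Kazlauskas rule predicts, to (2R,3R)-2-(6-ethyl-3,5-dimethyl-4-oxo-4H-pyran-2-yl)pentan-3-yl acetate F2. Unreacted (2S,3S)-alcohol 15 is separated and enters step 8.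

Step 9 (nickel reductive coupling). A pyranone lateral chloride and a 2,2-disubstituted vinyl bromide lie outside the reported scope; reduction of 18 or homocoupling may win, and the sense of induction is unverified. The fallback sets out from 15 (with 12) and returns at 19. Compound 15 is silylated (TBSOTf, 2,6-lutidine) and 16 is isolated. Deprotonation of its ethyl CH2 with LiN(SiMe3)2 (THF, −78 °C) gives the lithium dienolate of 16 F3, and ZnCl2 converts it into the chlorozinc dienolate of 16 F4. Alkenylation of this zinc dienolate with vinyl bromide 12, catalysed by Pd(dba)2 and P(t-Bu)3 in THF at rt (a polar enolate alkenylation in place of the radical coupling), gives 19 together with the C7 epimer of 19 F5. The two are separated by preparative HPLC and 19 enters step 10.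

Step 6 (substrate-controlled vinylogous aldol). The Felkin sense at C2 is reliable, but the 1,2-anti preference of the open transition state is not secured, and turnover depends on the silyloxypyrylium of the product passing its silyl group on. The fallback sets out from 11 (with 9) and returns at 12. Compound 11 is chlorinated with NCS (CH2Cl2, −78 °C; aq. NaHCO3) to racemic 2-(1-chloroethyl)-6-ethyl-3,5-dimethyl-4H-pyran-4-one F6. CrCl2 with catalytic LiI in THF at rt reduces it to the dichlorochromium dienolate of 10 F7, which is inert to the vinyl bromide in the absence of nickel salts. This adds to 9 in a Nozaki–Hiyama/chromium-Reformatsky manner through a closed chair transition state (anti and Felkin expected) to give 2-[(2R,3R,4R,5R,6E)-7-bromo-5-{[tert-butyl(dimethyl)silyl]oxy}-3-hydroxy-4,6-dimethylhept-6-en-2-yl]-6-ethyl-3,5-dimethyl-4H-pyran-4-one F8. TBSOTf/2,6-lutidine then gives 12.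

**Further compounds**

F1 | step 7 | racemic anti-2-ethyl-6-(3-hydroxypentan-2-yl)-3,5-dimethyl-4H-pyran-4-one [(2S,3S) and (2R,3R)] | CCc1oc([C@@H](C)[C@@H](O)CC)c(C)c(=O)c1C.CCc1oc([C@H](C)[C@H](O)CC)c(C)c(=O)c1C
F2 | step 7 | (2R,3R)-2-(6-ethyl-3,5-dimethyl-4-oxo-4H-pyran-2-yl)pentan-3-yl acetate | CCc1oc([C@H](C)[C@H](OC(C)=O)CC)c(C)c(=O)c1C
F3 | step 9 | lithium dienolate of 16, lithium (2Z)-6-[(2S,3S)-3-{[tert-butyl(dimethyl)silyl]oxy}pentan-2-yl]-2-ethylidene-3,5-dimethyl-2H-pyran-4-olate | C/C=C1\OC([C@@H](C)[C@@H](O[Si](C)(C)C(C)(C)C)CC)=C(C)C(O[Li])=C1C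
F4 | step 9 | chlorozinc dienolate of 16, chlorozinc (2Z)-6-[(2S,3S)-3-{[tert-butyl(dimethyl)silyl]oxy}pentan-2-yl]-2-ethylidene-3,5-dimethyl-2H-pyran-4-olate | C/C=C1\OC([C@@H](C)[C@@H](O[Si](C)(C)C(C)(C)C)CC)=C(C)C(O[Zn]Cl)=C1C
F5 | step 9 | C7 epimer of 19, the (2R,3R,4R,5R,6E,8S)-non-6-en-2-yl isomer | CCc1oc([C@H](C)[C@H](O[Si](C)(C)C(C)(C)C)[C@@H](C)[C@@H](O[Si](C)(C)C(C)(C)C)/C(C)=C/[C@H](C)c2oc([C@@H](C)[C@@H](O[Si](C)(C)C(C)(C)C)CC)c(C)c(=O)c2C)c(C)c(=O)c1C
F6 | step 6 | 2-(1-chloroethyl)-6-ethyl-3,5-dimethyl-4H-pyran-4-one (racemic) | CCc1oc(C(C)Cl)c(C)c(=O)c1C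
F7 | step 6 | dichlorochromium dienolate of 10, dichlorochromium (2Z)-6-ethyl-2-ethylidene-3,5-dimethyl-2H-pyran-4-olate | C/C=C1\OC(CC)=C(C)C(O[Cr](Cl)Cl)=C1C
F8 | step 6 | 2-[(2R,3R,4R,5R,6E)-7-bromo-5-{[tert-butyl(dimethyl)silyl]oxy}-3-hydroxy-4,6-dimethylhept-6-en-2-yl]-6-ethyl-3,5-dimethyl-4H-pyran-4-one | CCc1oc([C@H](C)[C@H](O)[C@@H](C)[C@@H](O[Si](C)(C)C(C)(C)C)/C(C)=C/Br)c(C)c(=O)c1C
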